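Numbering: dihydronaphthalene C1 (bears the pyranone), C2 (CO2Me), C3 (CO2H), C4, C4a, C5–C8 (ring A, O6 and O7), C8a; pyranone atoms are primed.
Retrosynthesis cuts, in order: the four O–benzyl bonds of a protected form; the C8a–C1 bond of ring B; the C1–C3' bond to the pyranone (Heck); the C1 methylene carbon (formaldehyde) and the C3=C4 bond (Stobbe).
Forward: ring A and the pyranone ring are bought intact; the C4–C3–C2–C1 chain is built on ring A and the bromopyranone is attached; ring B is the only ring made and is closed last.
Enabling feature: C1 is the β-carbon of the C2 ester and C8a is the ring A carbon para to O6, held next to C1 by the (E) C3=C4 styrene bond, so ring B is the 6-endo hydroarylation product of an acyclic (E,E)-2,3-bis(alkylidene)succinate.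
Stereochemistry: C1 from a chiral Brønsted acid that selects one helical conformer of the diene; C2 by protonation under thermodynamic (trans) control. The three carboxyl groups are told apart from the Stobbe step onwards.
Key step: step 7

Remark: the sense of induction of the chiral acid in step 7 cannot be predicted with certainty; the catalyst enantiomer to be used is the one that leads to the (1R) series.

Step 1
Reactants: 1 3,4-bis(benzyloxy)benzaldehyde; 2 dibenzyl succinate
Product: 3 (E)-3-(benzyloxycarbonyl)-4-[3,4-bis(benzyloxy)phenyl]but-3-enoic acid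
Conditions: KOtBu, tBuOH/THF, rt to 50 °C; then 1 M HCl
Reagents that add atoms: none
Why: Stobbe condensation: the succinate enolate adds to the aldehyde, the alkoxide lactonises onto the distal ester and base-induced opening of the lactone gives the (E)-arylidene half-ester (aryl cis to the CH2 arm), with the free acid on the CH2 arm and the benzyl ester on the alkene carbon, so the later C2 and C3 carboxyl groups are already differentiated.

Step 2
Reactants: 3 (E)-3-(benzyloxycarbonyl)-4-[3,4-bis(benzyloxy)phenyl]but-3-enoic acid
Product: 4 1-benzyl 4-methyl (E)-2-[3,4-bis(benzyloxy)benzylidene]succinate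
Conditions: MeI, KHCO3, DMF, rt
Reagents that add atoms: iodomethane, CI
Why: Carboxylate O-alkylation (SN2) with iodomethane under bicarbonate, which is too weak to enolise or isomerise the alkylidene succinate, installs the methyl ester that stays to the end.

Step 3
Reactants: 4 1-benzyl 4-methyl (E)-2-[3,4-bis(benzyloxy)benzylidene]succinate
Product: 5 1-benzyl 4-methyl (E)-2-[3,4-bis(benzyloxy)benzylidene]-3-methylenesuccinate
Conditions: (CH2O)n, K2CO3, Bu4NI (cat.), DMF, 60 °C
Reagents that add atoms: formaldehyde (from paraformaldehyde), C=O
Why: Aldol addition of the doubly activated CH2 (α to the ester and allylic) to formaldehyde and E1cB loss of water, the α-methylenation known for arylacetic esters and the same position at which second Stobbe condensations take place, should give the 2-arylidene-3-methylene succinate.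

Step 4
Reactants: 6 2-oxo-2H-pyran-6-carboxylic acid
Product: 7 benzyl 2-oxo-2H-pyran-6-carboxylate
Conditions: BnBr, KHCO3, DMF, rt
Reagents that add atoms: benzyl bromide, BrCc1ccccc1
Why: Carboxylate alkylation with benzyl bromide under bicarbonate gives the benzyl ester without opening the base-sensitive 2-pyranone ring.

Step 5
Reactants: 7 benzyl 2-oxo-2H-pyran-6-carboxylate
Product: 9 benzyl 3-bromo-2-oxo-2H-pyran-6-carboxylate, via dibromide adduct 8 (not isolated)
Conditions: Br2, CH2Cl2, 0 °C to rt; then Et3N, 0 °C
Reagents that add atoms: bromine, BrBr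
Why: Addition–elimination bromination of the 2-pyranone: bromine adds across the C3=C4 bond of the pyranone and triethylamine removes HBr from the adduct, which should leave bromine at C3 because C5 is deactivated as the β-carbon of the acrylate unit formed with the ester-bearing C6.

Step 6
Reactants: 5 1-benzyl 4-methyl (E)-2-[3,4-bis(benzyloxy)benzylidene]-3-methylenesuccinate; 9 benzyl 3-bromo-2-oxo-2H-pyran-6-carboxylate
Product: 10 1-benzyl 4-methyl (2E,3E)-2-[3,4-bis(benzyloxy)benzylidene]-3-{[6-(benzyloxycarbonyl)-2-oxo-2H-pyran-3-yl]methylidene}succinate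
Conditions: Pd(OAc)2 (5 mol%), P(o-tol)3 (10 mol%), NaHCO3, Bu4NCl, DMF, 80 °C
Reagents that add atoms: none
Why: Heck reaction: zerovalent palladium inserts into the C–Br bond of 9, the pyranonyl–palladium species adds to the terminal CH2 of the 1,1-disubstituted acrylate unit of 5 and β-hydride elimination, possible only towards C1, gives the trisubstituted alkene, expected mainly as the (E)-isomer (pyranone trans to the methyl ester) as in arylations of itaconates and taken on as that isomer, the trisubstituted arylidene bond being inert.

Step 7
Reactants: 10 1-benzyl 4-methyl (2E,3E)-2-[3,4-bis(benzyloxy)benzylidene]-3-{[6-(benzyloxycarbonyl)-2-oxo-2H-pyran-3-yl]methylidene}succinate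
Product: 11 3-benzyl 2-methyl (1R,2R)-6,7-bis(benzyloxy)-1-[6-(benzyloxycarbonyl)-2-oxo-2H-pyran-3-yl]-1,2-dihydronaphthalene-2,3-dicarboxylate
Conditions: chiral imidodiphosphorimidate acid HN[P(=NSO2CF3)(O2C20H10Ar2)]2 (each O2C20H10Ar2 a 1,1'-binaphthyl-2,2'-diyl unit of the same axial configuration, with Ar = 3,5-(CF3)2C6H3 at its 3,3'-positions; 5 mol%), CHCl3, 0 °C to rt
Reagents that add atoms: none
Why: Proposed new method: the confined chiral acid protonates the C2 methyl-ester carbonyl of 10 (binding at the more basic pyranone carbonyl is reversible and unproductive), so that C1 becomes the electrophilic end of a 1-hydroxyallyl cation; the ring A carbon para to the C6 benzyloxy group attacks C1, the arenium ion loses its proton and the ester enol is protonated at C2. The closest known reactions are the triflic-acid cyclisation of 2,3-bis(benzylidene)succinates to trans-1-aryl-1,2-dihydronaphthalene-2,3-dicarboxylates, which is this Friedel–Crafts (Michael-type hydroarylation) ring closure in racemic form, and the enantioselective Nazarov and hydroarylation cyclisations of carbonyl-activated olefins catalysed by imidodiphosphorimidate acids. Ring B closes in the 6-endo-trig mode at C1. C1 is under catalyst control: the twisted diene exists as rapidly interconverting P and M helical conformers, each of which can present only one face of C1 to C8a, and the chiral anion paired with the protonated ester should favour one of them; C2 is under substrate control, since the trans isomer with both substituents pseudoaxial is the thermodynamic one and is reached through the enol under the acidic conditions. The step needs regioselectivity for C8a over C5, which the para-directing C6 ether and the crowding of C5 between the side chain and that ether secure, and it needs the (E) geometry of C3=C4 from the Stobbe step, which holds C8a within reach of C1. The electron-poor pyranone raises the electrophilicity of C1 and offers no competing nucleophilic position.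

Step 8
Reactants: 11 3-benzyl 2-methyl (1R,2R)-6,7-bis(benzyloxy)-1-[6-(benzyloxycarbonyl)-2-oxo-2H-pyran-3-yl]-1,2-dihydronaphthalene-2,3-dicarboxylate
Product: 12 (1R,2R)-1-(6-carboxy-2-oxo-2H-pyran-3-yl)-6,7-dihydroxy-2-(methoxycarbonyl)-1,2-dihydronaphthalene-3-carboxylic acid
Conditions: BCl3 (1 M in CH2Cl2), pentamethylbenzene, CH2Cl2, −78 to −20 °C; aqueous work-up
Reagents that add atoms: none
Why: Lewis-acid debenzylation: BCl3 ionises the four benzyl–oxygen bonds (two aryl ethers, two esters) and pentamethylbenzene traps the benzyl cations by Friedel–Crafts alkylation, conditions under which the methyl ester, the pyranone, the C3=C4 bond and the two stereocentres should survive at low temperature.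

Compound list
1 | 3,4-bis(benzyloxy)benzaldehyde | O=Cc1ccc(OCc2ccccc2)c(OCc2ccccc2)c1 | starting material
2 | dibenzyl succinate | O=C(CCC(=O)OCc1ccccc1)OCc1ccccc1 | starting material
3 | (E)-3-(benzyloxycarbonyl)-4-[3,4-bis(benzyloxy)phenyl]but-3-enoic acid | OC(=O)C/C(C(=O)OCc1ccccc1)=C\c1ccc(OCc2ccccc2)c(OCc2ccccc2)c1 | intermediate
4 | 1-benzyl 4-methyl (E)-2-[3,4-bis(benzyloxy)benzylidene]succinate | COC(=O)C/C(C(=O)OCc1ccccc1)=C\c1ccc(OCc2ccccc2)c(OCc2ccccc2)c1 | intermediate
5 | 1-benzyl 4-methyl (E)-2-[3,4-bis(benzyloxy)benzylidene]-3-methylenesuccinate | COC(=O)C(=C)/C(C(=O)OCc1ccccc1)=C\c1ccc(OCc2ccccc2)c(OCc2ccccc2)c1 | intermediate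
6 | 2-oxo-2H-pyran-6-carboxylic acid | O=C(O)c1cccc(=O)o1 | starting material
7 | benzyl 2-oxo-2H-pyran-6-carboxylate | O=C(OCc1ccccc1)c1cccc(=O)o1 | intermediate
8 | benzyl trans-3,4-dibromo-2-oxo-3,4-dihydro-2H-pyran-6-carboxylate (dibromide adduct, racemic, one enantiomer drawn) | O=C(OCc1ccccc1)C1=C[C@H](Br)[C@@H](Br)C(=O)O1 | intermediate
9 | benzyl 3-bromo-2-oxo-2H-pyran-6-carboxylate | O=C(OCc1ccccc1)c1ccc(Br)c(=O)o1 | intermediate
10 | 1-benzyl 4-methyl (2E,3E)-2-[3,4-bis(benzyloxy)benzylidene]-3-{[6-(benzyloxycarbonyl)-2-oxo-2H-pyran-3-yl]methylidene}succinate | COC(=O)C(=C/c1ccc(C(=O)OCc2ccccc2)oc1=O)/C(C(=O)OCc1ccccc1)=C\c1ccc(OCc2ccccc2)c(OCc2ccccc2)c1 | intermediate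
11 | 3-benzyl 2-methyl (1R,2R)-6,7-bis(benzyloxy)-1-[6-(benzyloxycarbonyl)-2-oxo-2H-pyran-3-yl]-1,2-dihydronaphthalene-2,3-dicarboxylate | COC(=O)[C@H]1C(C(=O)OCc2ccccc2)=Cc2cc(OCc3ccccc3)c(OCc3ccccc3)cc2[C@@H]1c1ccc(C(=O)OCc2ccccc2)oc1=O | intermediate
12 | (1R,2R)-1-(6-carboxy-2-oxo-2H-pyran-3-yl)-6,7-dihydroxy-2-(methoxycarbonyl)-1,2-dihydronaphthalene-3-carboxylic acid | COC(=O)[C@H]1C(C(=O)O)=Cc2cc(O)c(O)cc2[C@@H]1c1ccc(C(=O)O)oc1=O | target

Total steps: 8. Longest linear sequence: 6 steps (steps 1, 2, 3, 6, 7, 8).

Steps most likely to fail

Step 7 (Proposed new method). The chiral acid may not activate the ester enough, or may discriminate poorly between the two helical conformers, so that the ring closure is slow or gives low enantiomeric purity. In that case 10 would be treated with excess trifluoromethanesulfonic acid in trifluoroacetic acid with pentamethylbenzene. This is the known strong-acid cyclisation of 2,3-bis(alkylidene)succinates, run under conditions that also cleave benzyl ethers and benzyl esters. It should give the racemic trans diacid, that is 12 together with its (1S,2S)-enantiomer F1. Resolution by crystallisation of the diastereomeric salts with an enantiopure amine such as cinchonidine, or by chromatography on a chiral stationary phase, would then give 12. This fallback sets out from 10 and returns to the route at 12.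

Step 6. The bromopyranone may decompose under basic palladium conditions, or insertion into the hindered 1,1-disubstituted alkene may be sluggish. The C1=C2 bond would then be made by aldol condensation. Compound 9 would be formylated (Pd(PPh3)4, CO, Bu3SnH, toluene, 50 °C) to benzyl 3-formyl-2-oxo-2H-pyran-6-carboxylate F2. The lithium enolate of 4 (LiHMDS, THF, −78 °C) would be added to F2 to give 1-benzyl 4-methyl (E)-2-[3,4-bis(benzyloxy)benzylidene]-3-{[6-(benzyloxycarbonyl)-2-oxo-2H-pyran-3-yl](hydroxy)methyl}succinate F3 as a mixture of diastereomers. Mesylation and base-induced elimination (MsCl, Et3N, then DBU, 0 °C) would lead to 10. This fallback sets out from 9 and 4 and returns at 10.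

Step 3. The electron-poor diene may oligomerise under the basic conditions, or the double bond may migrate in the dienolate. Compound 5 would then be assembled without an enolate. Wittig reaction of 1 with benzyl 2-bromo-2-(triphenylphosphoranylidene)acetate would give benzyl (Z)-2-bromo-3-[3,4-bis(benzyloxy)phenyl]acrylate F4. Stille coupling of F4 with methyl 2-(tributylstannyl)acrylate (Pd(PPh3)4, CuI, DMF, 50 °C), with retention of the alkene geometry, would give 5. This fallback sets out from 1 and returns at 5.

Further compounds
F1 | step 7 | (1S,2S)-1-(6-carboxy-2-oxo-2H-pyran-3-yl)-6,7-dihydroxy-2-(methoxycarbonyl)-1,2-dihydronaphthalene-3-carboxylic acid (enantiomer of 12) | COC(=O)[C@@H]1C(C(=O)O)=Cc2cc(O)c(O)cc2[C@H]1c1ccc(C(=O)O)oc1=O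
F2 | step 6 | benzyl 3-formyl-2-oxo-2H-pyran-6-carboxylate | O=Cc1ccc(C(=O)OCc2ccccc2)oc1=O
F3 | step 6 | 1-benzyl 4-methyl (E)-2-[3,4-bis(benzyloxy)benzylidene]-3-{[6-(benzyloxycarbonyl)-2-oxo-2H-pyran-3-yl](hydroxy)methyl}succinate (mixture of diastereomers) | COC(=O)C(C(O)c1ccc(C(=O)OCc2ccccc2)oc1=O)/C(C(=O)OCc1ccccc1)=C\c1ccc(OCc2ccccc2)c(OCc2ccccc2)c1
F4 | step 3 | benzyl (Z)-2-bromo-3-[3,4-bis(benzyloxy)phenyl]acrylate | O=C(OCc1ccccc1)/C(Br)=C/c1ccc(OCc2ccccc2)c(OCc2ccccc2)c1
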